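**Retrosynthetic overview**

1. Labdane numbering is used: decalin C1–C10, C18 (methyl) and C19 (acetoxymethyl) on C4, C20 (methyl) on C10, C17 (methyl) on C8, side chain C11–C16 on C9. The end game turns a C19 ester into CH2OAc and a C2 ketone into the alcohol, and dresses ring B from a C9 carbonyl (Negishi coupling of the side chain, hydroboration/oxidation to the C8 ketone, enol triflate, methyl coupling for C7=C8 and C17).
2. Key disconnection: ring A is closed onto ring B through C1–C2 (acylation of a zinc homoenolate) and C4–C5 (copper hydride reductive aldol) in one flask, from 2-(iodomethyl)-2-methylcyclohexane-1,3-dione and the acid chloride of an itaconic half-ester.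
3. Enabling feature: the quaternary C10 of ring B lies between C5 and C9. With both at the ketone level, ring B is a 2,2-disubstituted cyclohexane-1,3-dione with two enantiotopic carbonyls. The pair C1 (nucleophile)/C5 (electrophile), 1,3 across C10, matches the pair C2 (acyl)/C4 (enolate), 1,3 across C3, of the itaconyl unit, whose methylene becomes C18 and whose ester becomes C19.
4. The aldol hydroxyl at C5 is temporary: dehydration and hydrogen-atom-transfer hydrogenation give the trans ring fusion.
5. Ring order: ring B is bought, ring A is closed in the key step. C13 comes from methyl hydrogen (R)-3-methylglutarate.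

Key step: step 5

DTBM-SEGPHOS is used as whichever enantiomer steers the copper enolate in step 5 to the ring carbonyl that leads to 10; a first run shows the sense of induction.

**Route**

Step 1
Reactants: 1 2-methylcyclohexane-1,3-dione
Product: 2 2-(hydroxymethyl)-2-methylcyclohexane-1,3-dione
Conditions: 37% aq. CH2O, NaHCO3 (cat.), H2O/THF, 25 °C
Reagents that add atoms: formaldehyde, C=O
Why: Aldol hydroxymethylation of the doubly activated C–H of a 2-alkyl-1,3-dione should proceed under mild base and gives the still achiral quaternary carbon (future C10) that carries the future C1.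

Step 2
Reactants: 2 2-(hydroxymethyl)-2-methylcyclohexane-1,3-dione
Product: 3 2-(iodomethyl)-2-methylcyclohexane-1,3-dione
Conditions: I2, PPh3, imidazole, toluene, 60 °C
Reagents that add atoms: iodine, II
Why: Appel iodination (alkoxyphosphonium salt, displacement by iodide) should convert the primary alcohol without touching the non-enolisable dione; no stereocentre is involved.

Step 3
Reactants: 4 dimethyl itaconate
Product: 5 3-(methoxycarbonyl)but-3-enoic acid (itaconic acid 1-methyl ester)
Conditions: lipase (Candida antarctica lipase B, immobilised), phosphate buffer pH 7.2/MTBE, 30 °C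
Reagents that add atoms: water, O
Why: Lipase-catalysed ester hydrolysis should distinguish the unconjugated, less hindered ester from the acrylate ester and free only the carboxyl that becomes C2.

Step 4
Reactants: 5 3-(methoxycarbonyl)but-3-enoic acid
Product: 6 methyl 2-(2-chloro-2-oxoethyl)prop-2-enoate
Conditions: (COCl)2, DMF (cat.), CH2Cl2, 0 to 25 °C
Reagents that add atoms: oxalyl chloride, O=C(Cl)C(Cl)=O
Why: Acid chloride formation through the chloroiminium intermediate is base-free, so the acrylate should not migrate into conjugation.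

Step 5
Reactants: 3 2-(iodomethyl)-2-methylcyclohexane-1,3-dione; 6 methyl 2-(2-chloro-2-oxoethyl)prop-2-enoate
Product: 10 ring-A aldol (methyl 8a-hydroxy-1,4a-dimethyl-3,5-dioxodecahydronaphthalene-1-carboxylate; ester/8a-OH/4a-CH3 all cis; labdane positions: C2 and C9 ketones, C5–OH, C19 ester), via zinc homoenolate 7 (not isolated), via triketo acrylate 8 (not isolated), via silyl ether 9 (not isolated)
Conditions: Zn–Cu couple, toluene/DMA, 60 °C; Pd(PPh3)4 (2 mol %), 6, 0 to 25 °C; then Cu(OAc)2·H2O (5 mol %), DTBM-SEGPHOS (5.5 mol %, enantiomer chosen for 10 as drawn), (EtO)2MeSiH, toluene, −20 to 0 °C; 1 M HCl/THF work-up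
Reagents that add atoms: none
Why: Zinc inserts into the C–I bond to give the β-zincio dione 7 (no β-elimination is possible because C10 is quaternary), and zerovalent palladium couples it with acid chloride 6 (oxidative addition, transmetalation, reductive elimination) to form C1–C2 in triketo acrylate 8. The bisphosphine copper hydride then adds hydride to the acrylate methylene (which becomes the C18 methyl), and the copper enolate attacks one of the two enantiotopic ring carbonyls in an intramolecular aldol addition that forms C4–C5 and closes ring A in a 6-(enolexo)-exo-trig mode, after which the silane converts the copper aldolate into silyl ether 9 and regenerates the hydride. The closest known reactions are the palladium-catalysed acylation of zinc homoenolates with acid chlorides and the copper-hydride-catalysed conjugate reduction/aldol desymmetrisation of enoates tethered to 2,2-disubstituted cyclohexane-1,3-diones. C10 is set by the ligand, which decides which carbonyl is attacked; the C5 hydroxyl comes out cis to the C20 methyl because the tether from C10 can only reach the carbonyl face on its own side (cis-fused ketol); C4 is set by the metal-bridged, chair-like Zimmerman–Traxler transition state, which places the ester cis to the new hydroxyl and hence cis to C20, as C19 must be. The step needs conjugate rather than carbonyl hydride delivery and aldol addition to a ring carbonyl only: the acrylate is the sole conjugate acceptor, the C2 ketone is out of reach of the C4 enolate (a three-membered ring would result), and the non-enolisable dione cannot condense with itself.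

Step 6
Reactants: 10 ring-A aldol
Product: 11 methyl 1,4a-dimethyl-3,5-dioxo-1,2,3,4,4a,5,6,7-octahydronaphthalene-1-carboxylate (C5=C6 alkene; ester cis to 4a-CH3)
Conditions: Burgess reagent (MeO2CN–SO2NEt3 inner salt), toluene, 70 °C
Reagents that add atoms: none
Why: Burgess dehydration (syn elimination of the sulfamate) can only take a C6 hydrogen because C4 and C10 are quaternary, so the temporary C5 hydroxyl should leave as a single alkene.

Step 7
Reactants: 11 C5=C6 alkene
Product: 12 methyl 1,4a-dimethyl-3,5-dioxodecahydronaphthalene-1-carboxylate (trans-fused; C5–H trans to C20; ester cis to C20)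
Conditions: Mn(dpm)3 (10 mol %), PhSiH3, t-BuOOH, i-PrOH, 22 °C
Reagents that add atoms: none
Why: Hydrogen-atom-transfer hydrogenation (Mukaiyama type, Shenvi conditions) adds H• to C6, and the tertiary C5 radical should be reduced from the face opposite to the C19 ester and the C20 methyl, which gives the trans ring fusion.

Step 8
Reactants: 12 trans-fused diketo ester
Product: 13 methyl 3-hydroxy-1,4a-dimethyl-5-oxodecahydronaphthalene-1-carboxylate (equatorial C2–OH, trans to the C19 ester and to C20)
Conditions: ketoreductase (NADPH-dependent alcohol dehydrogenase, chosen from a panel), NADP+ (cat.), i-PrOH, phosphate buffer pH 7.0/DMSO, 30 °C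
Reagents that add atoms: none
Why: An enzymatic carbonyl reduction (ketoreductase class) should take the open C2 ketone and leave the neopentyl C9 ketone, and the enzyme, not the substrate, fixes the hydride face, so the equatorial alcohol that small hydrides would not give is reachable.

Step 9
Reactants: 13 C2 alcohol
Product: 14 TBS ether of 13 (C2–OTBS)
Conditions: TBSCl, imidazole, DMF, 25 °C
Reagents that add atoms: tert-butyldimethylsilyl chloride, CC(C)(C)[Si](C)(C)Cl
Why: Silylation of the only hydroxyl, an unhindered equatorial secondary alcohol, protects C2 through the enolate and organometallic steps.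

Step 10
Reactants: 14 TBS ether
Product: 15 C9 enol triflate (C9(OTf)=C8)
Conditions: KN(SiMe3)2, THF, −78 °C; PhNTf2, −78 to 0 °C
Reagents that add atoms: N-phenylbis(trifluoromethanesulfonimide), O=S(=O)(N(c1ccccc1)S(=O)(=O)C(F)(F)F)C(F)(F)F
Why: Enolate O-triflation: the C9 ketone can enolise only towards C8 because C10 is quaternary, and the C19 ester has no α-hydrogen, so one vinyl triflate should form.

Step 11
Reactants: 16 methyl hydrogen (R)-3-methylglutarate
Product: 17 methyl (R)-5-hydroxy-3-methylpentanoate
Conditions: BH3·SMe2, THF, 0 °C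
Reagents that add atoms: none
Why: Borane reduces the carboxylic acid through the acyloxyborane far faster than the ester and does not touch the stereocentre (future C13).

Step 12
Reactants: 17 methyl (R)-5-hydroxy-3-methylpentanoate
Product: 18 methyl (S)-5-iodo-3-methylpentanoate
Conditions: I2, PPh3, imidazole, CH2Cl2, 0 to 25 °C
Reagents that add atoms: iodine, II
Why: Appel iodination of the primary alcohol; the descriptor changes from R to S only because the priority order changes.

Step 13
Reactants: 18 methyl (S)-5-iodo-3-methylpentanoate; 15 C9 enol triflate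
Product: 20 C8=C9 alkene carrying the side chain on C9 (2-OTBS-labd-8-ene-15,19-dioic acid dimethyl ester lacking C17), via alkylzinc iodide 19 (not isolated)
Conditions: 18, Zn dust, LiCl, THF, 40 °C; then 15, PdCl2(dppf) (5 mol %), THF/NMP, 60 °C
Reagents that add atoms: none
Why: Negishi coupling of an ester-tolerant alkylzinc iodide with the vinyl triflate (zerovalent palladium, dppf to hold back β-hydride elimination) should attach the whole side chain at C9.

Step 14
Reactants: 20 C8=C9 alkene
Product: 22 C8 alcohol (C9–H and C8–OH on the face opposite to C20; side chain cis to C20), via alkylborane 21 (not isolated)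
Conditions: BH3·SMe2, THF, 0 to 25 °C; then H2O2, aq. NaOAc, 0 °C
Reagents that add atoms: hydrogen peroxide, OO
Why: Hydroboration–oxidation: boron should go to the less substituted C8 from the face away from the axial C20 methyl, and the hydrogen delivered syn to C9 leaves the side chain cis to C20.

Step 15
Reactants: 22 C8 alcohol
Product: 23 C8 ketone (side chain equatorial at C9)
Conditions: Dess–Martin periodinane, NaHCO3, CH2Cl2, 25 °C
Reagents that add atoms: none
Why: Dess–Martin oxidation under buffered conditions; C9 already has the more stable equatorial side chain, so enolisation would not change it.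

Step 16
Reactants: 23 C8 ketone
Product: 24 C8 enol triflate (C8(OTf)=C7)
Conditions: KN(SiMe3)2 (1.05 equiv), THF, −78 °C; PhNTf2
Reagents that add atoms: N-phenylbis(trifluoromethanesulfonimide), O=S(=O)(N(c1ccccc1)S(=O)(=O)C(F)(F)F)C(F)(F)F
Why: Kinetic deprotonation at the methylene C7 and not at the tertiary C9 (nor at the less acidic ester), then O-triflation, fixes the double bond at C7–C8.

Step 17
Reactants: 24 C8 enol triflate
Product: 25 dimethyl ester of 2-OTBS-labd-7-ene-15,19-dioic acid
Conditions: MeMgBr, Fe(acac)3 (5 mol %), THF/NMP, −30 °C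
Reagents that add atoms: methylmagnesium bromide, C[Mg]Br
Why: Iron-catalysed cross-coupling of an enol triflate with a Grignard reagent (Kochi–Fürstner type) installs C17 at a temperature at which both esters should survive.

Step 18
Reactants: 25 diester
Product: 26 19-methyl ester 15-acid (2-OTBS)
Conditions: LiOH, THF/MeOH/H2O, 25 °C; then 1 M HCl
Reagents that add atoms: lithium hydroxide, [Li+].[OH-]
Why: Saponification should touch only the open side-chain ester; the axial C19 ester on a quaternary carbon is inert at room temperature.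

Step 19
Reactants: 26 19-methyl ester 15-acid
Product: 27 19-hydroxy-2-OTBS-labd-7-en-15-oic acid
Conditions: LiEt3BH, THF, 0 to 40 °C; then 1 M HCl
Reagents that add atoms: none
Why: Hydride reduction with LiEt3BH takes the hindered ester to the primary alcohol and leaves the lithium carboxylate formed in situ.

Step 20
Reactants: 27 19-hydroxy acid
Product: 28 19-acetoxy-2-OTBS-labd-7-en-15-oic acid
Conditions: Ac2O, pyridine, DMAP (cat.), CH2Cl2, 0 °C; aq. NaHCO3, then pH 4
Reagents that add atoms: acetic anhydride, CC(=O)OC(C)=O
Why: DMAP-catalysed acetylation of the only free hydroxyl; the mixed anhydride formed at the acid is hydrolysed in the work-up.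

Step 21
Reactants: 28 19-acetoxy-2-OTBS acid
Product: 29 target, 19-acetoxy-2-hydroxylabd-7-en-15-oic acid (configuration as in the SMILES)
Conditions: HF·pyridine, THF, 0 to 25 °C
Reagents that add atoms: none
Why: Fluoride cleavage of the silyl ether in pyridine-buffered medium should leave the acetate and the trisubstituted alkene untouched.

**Compound list**

1 | 2-methylcyclohexane-1,3-dione | CC1C(=O)CCCC1=O | starting material
2 | 2-(hydroxymethyl)-2-methylcyclohexane-1,3-dione | CC1(CO)C(=O)CCCC1=O | intermediate
3 | 2-(iodomethyl)-2-methylcyclohexane-1,3-dione | CC1(CI)C(=O)CCCC1=O | intermediate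
4 | dimethyl itaconate | COC(=O)CC(=C)C(=O)OC | starting material
5 | 3-(methoxycarbonyl)but-3-enoic acid | OC(=O)CC(=C)C(=O)OC | intermediate
6 | methyl 2-(2-chloro-2-oxoethyl)prop-2-enoate | COC(=O)C(=C)CC(Cl)=O | intermediate
7 | [(1-methyl-2,6-dioxocyclohexyl)methyl]zinc iodide | CC1(C[Zn]I)C(=O)CCCC1=O | intermediate
8 | methyl 2-methylidene-5-(1-methyl-2,6-dioxocyclohexyl)-4-oxopentanoate | COC(=O)C(=C)CC(=O)CC1(C)C(=O)CCCC1=O | intermediate
9 | diethoxy(methyl)silyl ether of 10 | COC(=O)[C@]1(C)CC(=O)C[C@@]2(C)C(=O)CCC[C@@]12O[Si](C)(OCC)OCC | intermediate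
10 | methyl 8a-hydroxy-1,4a-dimethyl-3,5-dioxodecahydronaphthalene-1-carboxylate (ester, OH and 4a-CH3 all cis) | COC(=O)[C@]1(C)CC(=O)C[C@@]2(C)C(=O)CCC[C@@]12O | intermediate
11 | methyl 1,4a-dimethyl-3,5-dioxo-1,2,3,4,4a,5,6,7-octahydronaphthalene-1-carboxylate | COC(=O)[C@]1(C)CC(=O)C[C@@]2(C)C(=O)CCC=C12 | intermediate
12 | methyl 1,4a-dimethyl-3,5-dioxodecahydronaphthalene-1-carboxylate, trans-fused | COC(=O)[C@]1(C)CC(=O)C[C@@]2(C)C(=O)CCC[C@H]12 | intermediate
13 | methyl 3-hydroxy-1,4a-dimethyl-5-oxodecahydronaphthalene-1-carboxylate (equatorial OH) | COC(=O)[C@]1(C)C[C@@H](O)C[C@@]2(C)C(=O)CCC[C@H]12 | intermediate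
14 | TBS ether of 13 | COC(=O)[C@]1(C)C[C@@H](O[Si](C)(C)C(C)(C)C)C[C@@]2(C)C(=O)CCC[C@H]12 | intermediate
15 | C9 enol triflate | COC(=O)[C@]1(C)C[C@@H](O[Si](C)(C)C(C)(C)C)C[C@@]2(C)C(OS(=O)(=O)C(F)(F)F)=CCC[C@H]12 | intermediate
16 | methyl hydrogen (R)-3-methylglutarate | OC(=O)C[C@@H](C)CC(=O)OC | starting material
17 | methyl (R)-5-hydroxy-3-methylpentanoate | OCC[C@@H](C)CC(=O)OC | intermediate
18 | methyl (S)-5-iodo-3-methylpentanoate | ICC[C@@H](C)CC(=O)OC | intermediate
19 | [(3S)-5-methoxy-3-methyl-5-oxopentyl]zinc iodide | I[Zn]CC[C@@H](C)CC(=O)OC | intermediate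
20 | C8=C9 alkene with side chain on C9 | COC(=O)[C@]1(C)C[C@@H](O[Si](C)(C)C(C)(C)C)C[C@@]2(C)C(CC[C@@H](C)CC(=O)OC)=CCC[C@H]12 | intermediate
21 | C8 alkylborane | COC(=O)[C@]1(C)C[C@@H](O[Si](C)(C)C(C)(C)C)C[C@@]2(C)[C@H](CC[C@@H](C)CC(=O)OC)[C@@H](B)CC[C@H]12 | intermediate
22 | C8 alcohol | COC(=O)[C@]1(C)C[C@@H](O[Si](C)(C)C(C)(C)C)C[C@@]2(C)[C@H](CC[C@@H](C)CC(=O)OC)[C@@H](O)CC[C@H]12 | intermediate
23 | C8 ketone | COC(=O)[C@]1(C)C[C@@H](O[Si](C)(C)C(C)(C)C)C[C@@]2(C)[C@H](CC[C@@H](C)CC(=O)OC)C(=O)CC[C@H]12 | intermediate
24 | C8 enol triflate | COC(=O)[C@]1(C)C[C@@H](O[Si](C)(C)C(C)(C)C)C[C@@]2(C)[C@H](CC[C@@H](C)CC(=O)OC)C(OS(=O)(=O)C(F)(F)F)=CC[C@H]12 | intermediate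
25 | dimethyl ester of 2-OTBS-labd-7-ene-15,19-dioic acid | COC(=O)[C@]1(C)C[C@@H](O[Si](C)(C)C(C)(C)C)C[C@@]2(C)[C@H](CC[C@@H](C)CC(=O)OC)C(C)=CC[C@H]12 | intermediate
26 | 19-methyl ester 15-acid | COC(=O)[C@]1(C)C[C@@H](O[Si](C)(C)C(C)(C)C)C[C@@]2(C)[C@H](CC[C@@H](C)CC(=O)O)C(C)=CC[C@H]12 | intermediate
27 | 19-hydroxy-2-OTBS-labd-7-en-15-oic acid | OC[C@]1(C)C[C@@H](O[Si](C)(C)C(C)(C)C)C[C@@]2(C)[C@H](CC[C@@H](C)CC(=O)O)C(C)=CC[C@H]12 | intermediate
28 | 19-acetoxy-2-OTBS-labd-7-en-15-oic acid | CC(=O)OC[C@]1(C)C[C@@H](O[Si](C)(C)C(C)(C)C)C[C@@]2(C)[C@H](CC[C@@H](C)CC(=O)O)C(C)=CC[C@H]12 | intermediate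
29 | CNP0162900.1, 19-acetoxy-2-hydroxylabd-7-en-15-oic acid | CC(=O)OC[C@]1(C)C[C@@H](O)C[C@@]2(C)[C@H](CC[C@@H](C)CC(=O)O)C(C)=CC[C@H]12 | target

**Step count**

Total: 21 steps. Longest linear sequence: 17 steps (1, 2, 5, 6, 7, 8, 9, 10, 13, 14, 15, 16, 17, 18, 19, 20, 21).

**Steps most likely to fail**

Step 5. The acrylate double bond of 8 may migrate into conjugation with the C2 ketone before hydride delivery. The copper catalyst may discriminate the two ring carbonyls poorly, because phosphine and zinc salts from the first stage compete for copper. The aldol at the congested C4–C5 bond may revert. The fallback sets out from 3 and returns at 10; it desymmetrises first, with an enzyme, and closes the ring afterwards on a single ketone. A ketoreductase (NADP+, isopropanol) reduces one carbonyl of 3 to (hydroxy)(iodomethyl) ketone F1. TBSCl/imidazole gives silyl ether F2. Zinc insertion and Pd(PPh3)4-catalysed acylation with 6 give the isolated keto acrylate F3. [(Ph3P)CuH]6 in toluene at −40 °C performs the reductive aldol, now only diastereoselective, to the silyl-protected aldol F4. HF·pyridine gives diol F5, and Dess–Martin periodinane oxidises its secondary alcohol to the ketone, which gives 10.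

Step 14. Borane may reduce the side-chain ester in competition with the slow hydroboration of the hindered trisubstituted alkene, or may add with poor facial control. The fallback sets out from 20 and returns at 23. mCPBA epoxidises the C8=C9 bond from the face away from C20 to give epoxide F6. BF3·OEt2 opens it at the tertiary C9, and a 1,2-hydride shift (Meinwald rearrangement) gives the C8 ketone, first as the C9 epimer F7. DBU equilibrates F7 to the equatorial side chain, that is 23.

Step 8. The bulky diketone may bind poorly to the enzyme (low conversion), or the enzyme may not distinguish C2 from C9. The fallback sets out from 12 and returns at 13. LiBH(s-Bu)3 at −78 °C reduces only the less hindered C2 ketone, from the face away from the two axial groups, to the axial alcohol F8. A Mitsunobu reaction (PPh3, diisopropyl azodicarboxylate, 4-nitrobenzoic acid) inverts it to the equatorial 4-nitrobenzoate F9. K2CO3 in methanol cleaves the ester to 13.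

Further compounds
F1 | step 5 | 3-hydroxy-2-(iodomethyl)-2-methylcyclohexanone (C10 as in 10; OH shown cis to the methyl, its configuration is lost later) | IC[C@@]1(C)[C@H](O)CCCC1=O
F2 | step 5 | TBS ether of F1 | IC[C@@]1(C)[C@H](O[Si](C)(C)C(C)(C)C)CCCC1=O
F3 | step 5 | methyl 5-[2-(tert-butyldimethylsilyloxy)-1-methyl-6-oxocyclohexyl]-2-methylidene-4-oxopentanoate | COC(=O)C(=C)CC(=O)C[C@@]1(C)[C@H](O[Si](C)(C)C(C)(C)C)CCCC1=O
F4 | step 5 | C9 silyl ether analogue of 10 (C9–OTBS in place of the ketone) | COC(=O)[C@]1(C)CC(=O)C[C@@]2(C)[C@H](O[Si](C)(C)C(C)(C)C)CCC[C@@]12O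
F5 | step 5 | C5,C9-diol analogue of 10 | COC(=O)[C@]1(C)CC(=O)C[C@@]2(C)[C@H](O)CCC[C@@]12O
F6 | step 14 | C8,C9-epoxide of 20 (oxygen on the face opposite to C20) | COC(=O)[C@]1(C)C[C@@H](O[Si](C)(C)C(C)(C)C)C[C@@]2(C)[C@@]3(CC[C@@H](C)CC(=O)OC)O[C@H]3CC[C@H]12
F7 | step 14 | C9 epimer of 23 | COC(=O)[C@]1(C)C[C@@H](O[Si](C)(C)C(C)(C)C)C[C@@]2(C)[C@@H](CC[C@@H](C)CC(=O)OC)C(=O)CC[C@H]12
F8 | step 8 | C2 epimer of 13 (axial alcohol) | COC(=O)[C@]1(C)C[C@H](O)C[C@@]2(C)C(=O)CCC[C@H]12
F9 | step 8 | 4-nitrobenzoate of 13 | COC(=O)[C@]1(C)C[C@@H](OC(=O)c3ccc(cc3)[N+](=O)[O-])C[C@@]2(C)C(=O)CCC[C@H]12
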